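# Proposed total synthesis of 5-(6-bromo-4-methoxy-1H-indol-3-yl)-2-(5-bromo-1H-pyrrol-2-yl)oxazole (13)

## The problem

Target 13 is a chain of three five-membered-ring heteroaromatics: a 6-bromo-4-methoxyindole bonded through C3 to C5 of an oxazole, whose C2 carries a 5-bromopyrrol-2-yl group, while oxazole C4 bears only hydrogen. There is no stereocentre, so the difficulty lies in regiochemistry and chemoselectivity: two heteroaryl–heteroaryl C–C bonds flank a 2,5-disubstituted oxazole, and indole C3 sits next to the peri 4-methoxy group. The two bromine atoms sit on different electron-rich rings (indole C6, pyrrole C5). A late electrophilic bromination would have to choose among indole C2, C5 and C7, oxazole C4 and three pyrrole positions, so both halogens are best brought in with the building blocks. They must then survive every later step, which speaks against zerovalent palladium, hydrogenolysis and halogen–metal exchange once the halides are in place. Both N–H groups are free in the target; the 2-bromopyrrole is sensitive to strong acid (protodebromination, oligomerisation) and the methoxyindole to over-oxidation. The enabling feature is that oxazole atoms O1, C2, N3, C4 and C5 map one for one onto the amide oxygen, amide carbon, nitrogen, α-carbon and β-carbon of an N-(pyrrole-2-carbonyl)tryptophan: only the O1–C5 bond and two unsaturations are missing, and the amino acid carboxyl on C4 can leave as CO2. C5 is the carbon attached to indole C3, the one position from which hydride can be removed because the indole nitrogen stabilises the resulting cation, and the amide oxygen lies five atoms away from it.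

## Retrosynthesis

**13 back to 12 and 11.** The first move adds a group instead of cutting a bond: the C4–H bond of 13 is traced back to C4–CO2H in acid 12 and from there to methyl ester 11. This carboxyl makes the oxazole recognisable as an amino acid derivative, and two steps further back it is the group that turns the alkene of 6 into a Michael acceptor. Forward, ester hydrolysis must leave three heteroaromatic rings untouched. The protodecarboxylation must spare two C–Br bonds, which favours a silver catalyst over copper at high temperature and excludes palladium.

**11 back to 8.** The O1–C5 bond is cut and the C4–C5 and C2–N3 unsaturations are removed, which opens the central ring to the acyclic N-acyl tryptophan ester 8. Neighbouring cuts at the indole–oxazole or oxazole–pyrrole bond would call for cross-coupling beside two aryl bromides and for N-protection. This cut turns both inter-ring bonds into ordinary bonds, an sp3 C–C bond to indole C3 and an amide. Precursor 8 has no ring to build and one stereocentre that is erased in the forward step, so it can be racemic. Forward, an oxidant (DDQ) must remove hydride twice from the indolylic carbon, the amide oxygen must trap the cation, and the bromopyrrole must be left alone.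

**8 back to 6 and 7.** The bond between indole C3 and the β-carbon is cut, giving the commercial indole 7 and the dehydroalanine amide 6. The alternative of preparing the free bromomethoxytryptophan first and acylating it would need a separate amino acid synthesis with protection and deprotection at nitrogen. Conjugate addition delivers 8 directly and convergently, and its lack of stereocontrol costs nothing. Forward, the indole must attack the β-carbon through C3 and not the α-carbon of an N-acylimine tautomer. A chelating Lewis acid (EtAlCl2) bound to the ester and amide carbonyls of 6 is the known way to secure this.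

**6 back to 4, 1 and 2.** The alkene of 6 comes from β-elimination of the serine amide 4 (C–O cut after activation), and 4 from amide formation between the commercial acid 1 and serine ester hydrochloride 2. Serine serves as a masked dehydroalanine. Both steps are routine and place the pyrrole bromine at the outset.

## Roads not taken

Alternative 1: The cut goes through the five-membered ring of the indole (N1–C2 and C3–C3a), leading back to 5-bromo-2-iodo-3-methoxyaniline A2 and the silylalkyne A3, an oxazole carrying an N-SEM-pyrrol-2-yl group at C2 and a trimethylsilylethynyl group at C5.
- Forward step: a Larock heteroannulation. Pd(OAc)2 (a divalent palladium precatalyst reduced in the flask to zerovalent palladium), LiCl and K2CO3 in DMF would insert into the C–I bond, carbopalladate the alkyne with the silyl group ending next to nitrogen, and close the ring to the 2-silylindole A1.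
- Merits: the benzenoid substitution pattern is fixed by the aniline, the indole–oxazole bond forms with defined regiochemistry, and two bonds and a ring arise in one step. In convergence this is better than the chosen plan.
- Weak points: the iodine of A2 is flanked by the amino and methoxy groups, which slows oxidative addition. A2 and A1 both carry an aryl bromide that zerovalent palladium can attack at the temperature needed. A3 already contains the pyrrolyl-oxazole, so the oxazole problem is moved, not solved. A1 lacks the pyrrole bromine, so desilylation, SEM removal and a site-selective bromination beside a methoxyindole would still follow.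
- Comparison: the chosen plan sets against the higher convergence its freedom from palladium and protecting groups, both bromines in place from the start, and six steps from three catalogue compounds.

Alternative 2: The cut is at oxazole C4–C5 and O1–C2, leading to the N-SEM indole-3-carbaldehyde A5 and TosMIC A6.
- Forward step: a van Leusen oxazole synthesis. With K2CO3 in refluxing methanol, the isocyanide carbanion adds to the aldehyde, the alkoxide closes onto the isocyanide carbon and toluenesulfinate is lost, giving the 5-(indol-3-yl)oxazole A4.
- Merits: the ring-forming step is more dependable than a DDQ closure. A5 is two routine operations from indole 7, C4–H arises directly so no decarboxylation is needed, and no oxidant meets the methoxyindole. In these respects this road is better than the chosen one.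
- Weak points: A4 has a free C2–H, so the pyrrole must be attached afterwards by C2 metalation and cross-coupling or by direct C–H arylation. Metallated oxazoles ring-open to isocyano enolates, strong bases threaten the C–Br bond, and zerovalent palladium must distinguish the coupling halide from the indole bromide. The pyrrole partner would need N-protection and either two different halogens or a late bromination, and SEM removal from the indole nitrogen is often sluggish.
- Comparison: the step count is similar. The chosen plan sets against the more reliable key step that both inter-ring bonds and both bromines exist before the ring is formed, and that no organometallic step ever meets an aryl bromide.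

Alternative 3: The cut goes through the pyrrole ring, leading to the 2-acetyloxazole oxime A8 and acetylene A9.
- Forward step: a Trofimov pyrrole synthesis in KOH/DMSO at about 100 °C. O-vinylation of the oximate, a [3,3] shift that forms pyrrole C3–C4 and a condensation that forms N1–C5 would give the N–H pyrrole A7.
- Merits: the pyrrole comes from the cheapest two-carbon unit with C3 to C5 unsubstituted and the N–H free.
- Weak points: a superbasic medium at 100 °C exposes the aryl bromide and the oxazole ring to hydroxide. N-vinylation of the product by excess acetylene is the usual side reaction, and acetylene must be handled hot. A8 presupposes the complete indolyl-oxazole plus C2 acylation and oximation, and A7 still lacks the pyrrole bromine and carries SEM.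
- Comparison: this is the longest of the four roads. Its only gain, not needing the bromopyrrole acid 1, is small because 1 is commercial, and the chosen plan is better on step count, halogen placement and mildness.

Key step: step 4

Assumption (remark on the chemistry): tryptophan amide 8 is planned as the racemate because its only stereocentre becomes sp2 in step 4; serine ester 2 is used as its commercial hydrochloride, and acid 1 and indole 7 are taken as catalogue compounds.

## Route

Step 1
Reactants: 1 5-bromo-1H-pyrrole-2-carboxylic acid; 2 L-serine methyl ester hydrochloride
Product: 4 methyl N-(5-bromo-1H-pyrrole-2-carbonyl)-L-serinate, via benzotriazol-1-yl ester 3 (not isolated)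
Conditions: EDC·HCl, HOBt, N-methylmorpholine, DMF, 0 °C to rt
Reagents that add atoms: none
Why: Carbodiimide amide coupling through the HOBt active ester 3; the primary amine of 2 outcompetes its hydroxyl and the weakly nucleophilic pyrrole N–H, so no protection is needed, and the serine stereocentre is carried unchanged but has no later role.

Step 2
Reactants: 4 methyl N-(5-bromo-1H-pyrrole-2-carbonyl)-L-serinate
Product: 6 methyl 2-[(5-bromo-1H-pyrrole-2-carbonyl)amino]acrylate, via O-mesylate 5 (not isolated)
Conditions: MsCl, Et3N (excess), CH2Cl2, 0 °C to rt
Reagents that add atoms: none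
Why: Sulfonylation of the primary alcohol followed by E1cB β-elimination of methanesulfonate, the standard serine-to-dehydroalanine dehydration; the ester acidifies the α-proton so that Et3N suffices, and the stereocentre is deliberately removed.

Step 3
Reactants: 6 methyl 2-[(5-bromo-1H-pyrrole-2-carbonyl)amino]acrylate; 7 6-bromo-4-methoxy-1H-indole
Product: 8 methyl N-(5-bromo-1H-pyrrole-2-carbonyl)-6-bromo-4-methoxytryptophanate (racemic)
Conditions: EtAlCl2 (hexane solution, about 3 equiv), CH2Cl2, 0 °C to rt; aq. NaHCO3 work-up
Reagents that add atoms: none
Why: Lewis-acid-mediated Friedel–Crafts conjugate addition of an indole to a 2-amidoacrylate: EtAlCl2 chelates the ester and amide carbonyls of 6, and indole 7 attacks the β-carbon through C3, its most nucleophilic position. The new α-stereocentre arises by unselective protonation of the aluminium enolate, so 8 is racemic, which is harmless because that centre becomes sp2 in step 4.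

Step 4
Reactants: 8 methyl N-(5-bromo-1H-pyrrole-2-carbonyl)-6-bromo-4-methoxytryptophanate (racemic)
Product: 11 methyl 5-(6-bromo-4-methoxy-1H-indol-3-yl)-2-(5-bromo-1H-pyrrol-2-yl)oxazole-4-carboxylate, via alkylideneindolenine 9 (not isolated), via oxazoline 10 (not isolated)
Conditions: DDQ (2.5 equiv), anhydrous THF, 4 Å molecular sieves, reflux, N2
Reagents that add atoms: none
Why: Yonemitsu oxidation: DDQ complexes the electron-rich methoxyindole and abstracts hydride from the β-CH2, the only C–H whose cation is stabilised by the indole nitrogen, giving the 3-alkylideneindoleninium ion (the N-protonated form of 9). The amide oxygen, five atoms away, adds to the exocyclic carbon in a 5-exo-trig closure that forms the O1–C5 bond and restores the indole, giving oxazoline 10. A second equivalent of DDQ again removes hydride from C5, which is still an indol-3-ylmethyl position, and loss of the ester-acidified C4 proton aromatises the ring to oxazole 11. The closest known reaction type is the DDQ-mediated conversion of N-acyl tryptophan esters into 5-(indol-3-yl)oxazole-4-carboxylates in dry refluxing THF. No stereocentre survives, since the α-centre of 8 and the transient C5 centre of 10 both become sp2, which is why racemic 8 is adequate. The step needs site selectivity for the tryptophan β-position and chemoselective trapping by the amide oxygen: the first rests on the free indole N–H and the methoxy donor set against a pyrrole deactivated by its 2-carbonyl and 5-bromo groups, the second on strictly anhydrous conditions and the intramolecular position of the oxygen. A quinone oxidant does not address either C–Br bond.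

Step 5
Reactants: 11 methyl 5-(6-bromo-4-methoxy-1H-indol-3-yl)-2-(5-bromo-1H-pyrrol-2-yl)oxazole-4-carboxylate
Product: 12 5-(6-bromo-4-methoxy-1H-indol-3-yl)-2-(5-bromo-1H-pyrrol-2-yl)oxazole-4-carboxylic acid
Conditions: LiOH·H2O, THF/MeOH/H2O, rt to 40 °C; then 1 M HCl, 0 °C, to pH 3
Reagents that add atoms: lithium hydroxide, [Li+].[OH-]
Why: Ester saponification by acyl–oxygen cleavage; the oxazole, both aryl bromides and both N–H rings tolerate aqueous hydroxide near room temperature, and the acidification is kept cold and brief to spare the bromopyrrole.

Step 6
Reactants: 12 5-(6-bromo-4-methoxy-1H-indol-3-yl)-2-(5-bromo-1H-pyrrol-2-yl)oxazole-4-carboxylic acid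
Product: 13 5-(6-bromo-4-methoxy-1H-indol-3-yl)-2-(5-bromo-1H-pyrrol-2-yl)oxazole
Conditions: Ag2CO3 (10 mol %), AcOH (5 mol %), DMSO, 120 °C
Reagents that add atoms: none
Why: Silver-catalysed protodecarboxylation of a heteroaryl carboxylic acid whose carboxyl carbon is adjacent to a ring heteroatom (here N3): the monovalent silver carboxylate extrudes CO2 to a C4–silver species that AcOH protonates. Silver does not insert into aryl C–Br bonds, so both bromines should be retained.

## Compound list

1 | 5-bromo-1H-pyrrole-2-carboxylic acid | O=C(O)c1ccc(Br)[nH]1 | starting material
2 | L-serine methyl ester hydrochloride, (S) | COC(=O)[C@@H](N)CO.Cl | starting material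
3 | 1H-benzotriazol-1-yl 5-bromo-1H-pyrrole-2-carboxylate (active ester, not isolated) | O=C(On1nnc2ccccc21)c1ccc(Br)[nH]1 | intermediate
4 | methyl N-(5-bromo-1H-pyrrole-2-carbonyl)-L-serinate, (S) | COC(=O)[C@@H](NC(=O)c1ccc(Br)[nH]1)CO | intermediate
5 | methyl (S)-2-[(5-bromo-1H-pyrrole-2-carbonyl)amino]-3-(methylsulfonyloxy)propanoate (not isolated) | COC(=O)[C@@H](NC(=O)c1ccc(Br)[nH]1)COS(C)(=O)=O | intermediate
6 | methyl 2-[(5-bromo-1H-pyrrole-2-carbonyl)amino]prop-2-enoate | C=C(NC(=O)c1ccc(Br)[nH]1)C(=O)OC | intermediate
7 | 6-bromo-4-methoxy-1H-indole | COc1cc(Br)cc2[nH]ccc12 | starting material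
8 | methyl 2-[(5-bromo-1H-pyrrole-2-carbonyl)amino]-3-(6-bromo-4-methoxy-1H-indol-3-yl)propanoate, racemic | COC(=O)C(Cc1c[nH]c2cc(Br)cc(OC)c12)NC(=O)c1ccc(Br)[nH]1 | intermediate
9 | methyl 3-(6-bromo-4-methoxy-3H-indol-3-ylidene)-2-[(5-bromo-1H-pyrrole-2-carbonyl)amino]propanoate (alkene geometry undefined, not isolated) | COC(=O)C(NC(=O)c1ccc(Br)[nH]1)C=C1C=Nc2cc(Br)cc(OC)c21 | intermediate
10 | methyl 5-(6-bromo-4-methoxy-1H-indol-3-yl)-2-(5-bromo-1H-pyrrol-2-yl)-4,5-dihydrooxazole-4-carboxylate (diastereomer mixture, not isolated) | COC(=O)C1N=C(c2ccc(Br)[nH]2)OC1c1c[nH]c2cc(Br)cc(OC)c12 | intermediate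
11 | methyl 5-(6-bromo-4-methoxy-1H-indol-3-yl)-2-(5-bromo-1H-pyrrol-2-yl)oxazole-4-carboxylate | COC(=O)c1nc(-c2ccc(Br)[nH]2)oc1-c1c[nH]c2cc(Br)cc(OC)c12 | intermediate
12 | 5-(6-bromo-4-methoxy-1H-indol-3-yl)-2-(5-bromo-1H-pyrrol-2-yl)oxazole-4-carboxylic acid | O=C(O)c1nc(-c2ccc(Br)[nH]2)oc1-c1c[nH]c2cc(Br)cc(OC)c12 | intermediate
13 | 5-(6-bromo-4-methoxy-1H-indol-3-yl)-2-(5-bromo-1H-pyrrol-2-yl)oxazole | COc1cc(Br)cc2[nH]cc(-c3cnc(-c4ccc(Br)[nH]4)o3)c12 | target

## Step count and least certain steps

Total: 6 steps. Longest linear sequence: 6 steps (from 1 and 2 to 13; indole 7 enters at step 3).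

**Step 4 (key step).**
- What may go wrong: the indoleninium ion may lose its α-proton faster than the amide oxygen closes, diverting material to an α,β-dehydro amino ester. Adventitious water may intercept the cation, giving oxidation at the β-carbon without ring closure. Excess quinone may over-oxidise or oligomerise the methoxyindole. The peri methoxy group may twist the indole out of conjugation with C5 and slow the second hydride abstraction, so that the sequence stalls at the dihydro stage.
- Fallback: it sets out from 8 and returns at 11, and makes water the intended nucleophile. DDQ in THF/H2O (9:1) at 0 °C to rt should give the β-keto ester methyl 3-(6-bromo-4-methoxy-1H-indol-3-yl)-2-[(5-bromo-1H-pyrrole-2-carbonyl)amino]-3-oxopropanoate F1. A Robinson–Gabriel cyclodehydration (PPh3, I2, Et3N, CH2Cl2) then forms the same O1–C5 bond from the ketone and gives 11.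

**Step 3.**
- What may go wrong: the pyrrole N–H, the amide and the methoxy group may sequester the Lewis acid. The indole may add at the α-carbon through the N-acylimine tautomer of the acrylate if adventitious protic acid takes over. The peri methoxy group may retard C3 attack, and the dehydroalanine may polymerise.
- Fallback: it sets out from indole 7 and acid 1 and returns at 8. Methyl bromopyruvate is condensed with hydroxylamine hydrochloride to methyl 3-bromo-2-(hydroxyimino)propanoate F2. With Na2CO3 in CH2Cl2 this loses HBr to the transient nitrosoalkene methyl 2-nitrosoacrylate F3, which indole 7 captures at C3 to give methyl 3-(6-bromo-4-methoxy-1H-indol-3-yl)-2-(hydroxyimino)propanoate F4. Zn dust in AcOH reduces the oxime to racemic methyl 6-bromo-4-methoxytryptophanate F5 without touching the aryl bromide. EDC/HOBt coupling with acid 1, through active ester 3, then gives 8.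

**Step 6.**
- What may go wrong: the 2-bromopyrrole may suffer protodebromination or thermal degradation at 120 °C. The N–H heterocycles may bind the silver and leave the decarboxylation incomplete. The electron-rich indolyl-oxazole may be protonated elsewhere and decompose.
- Fallback: it sets out from 8 and returns at 13, removing the carboxyl before the aromatic ring exists. Oxidation of 8 with DDQ in THF/H2O gives the β-keto ester F1, the compound of the fallback for step 4. LiOH saponification gives 3-(6-bromo-4-methoxy-1H-indol-3-yl)-2-[(5-bromo-1H-pyrrole-2-carbonyl)amino]-3-oxopropanoic acid F6, which as a β-keto acid should lose CO2 on acidification and gentle warming without any metal. The resulting α-amido ketone N-[2-(6-bromo-4-methoxy-1H-indol-3-yl)-2-oxoethyl]-5-bromo-1H-pyrrole-2-carboxamide F7 is closed by Robinson–Gabriel cyclodehydration (PPh3, C2Cl6, Et3N, MeCN) to give 13 directly.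

## Further compounds

F1 | step 4 | methyl 3-(6-bromo-4-methoxy-1H-indol-3-yl)-2-[(5-bromo-1H-pyrrole-2-carbonyl)amino]-3-oxopropanoate (racemic) | COC(=O)C(NC(=O)c1ccc(Br)[nH]1)C(=O)c1c[nH]c2cc(Br)cc(OC)c12
F2 | step 3 | methyl 3-bromo-2-(hydroxyimino)propanoate | COC(=O)C(CBr)=NO
F3 | step 3 | methyl 2-nitrosoacrylate (transient) | C=C(N=O)C(=O)OC
F4 | step 3 | methyl 3-(6-bromo-4-methoxy-1H-indol-3-yl)-2-(hydroxyimino)propanoate | COC(=O)C(Cc1c[nH]c2cc(Br)cc(OC)c12)=NO
F5 | step 3 | methyl 6-bromo-4-methoxytryptophanate (racemic) | COC(=O)C(N)Cc1c[nH]c2cc(Br)cc(OC)c12
F6 | step 6 | 3-(6-bromo-4-methoxy-1H-indol-3-yl)-2-[(5-bromo-1H-pyrrole-2-carbonyl)amino]-3-oxopropanoic acid (racemic, transient) | OC(=O)C(NC(=O)c1ccc(Br)[nH]1)C(=O)c1c[nH]c2cc(Br)cc(OC)c12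
F7 | step 6 | N-[2-(6-bromo-4-methoxy-1H-indol-3-yl)-2-oxoethyl]-5-bromo-1H-pyrrole-2-carboxamide | O=C(CNC(=O)c1ccc(Br)[nH]1)c1c[nH]c2cc(Br)cc(OC)c12
A1 | alternative 1 | 6-bromo-4-methoxy-3-{2-[1-(2-trimethylsilylethoxymethyl)pyrrol-2-yl]oxazol-5-yl}-2-(trimethylsilyl)-1H-indole | COc1cc(Br)cc2[nH]c([Si](C)(C)C)c(-c3cnc(-c4cccn4COCC[Si](C)(C)C)o3)c12
A2 | alternative 1 | 5-bromo-2-iodo-3-methoxyaniline | COc1cc(Br)cc(N)c1I
A3 | alternative 1 | 2-[1-(2-trimethylsilylethoxymethyl)pyrrol-2-yl]-5-[(trimethylsilyl)ethynyl]oxazole | C[Si](C)(C)C#Cc1cnc(-c2cccn2COCC[Si](C)(C)C)o1
A4 | alternative 2 | 5-[6-bromo-4-methoxy-1-(2-trimethylsilylethoxymethyl)indol-3-yl]oxazole | COc1cc(Br)cc2c1c(-c1cnco1)cn2COCC[Si](C)(C)C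
A5 | alternative 2 | 6-bromo-4-methoxy-1-(2-trimethylsilylethoxymethyl)indole-3-carbaldehyde | COc1cc(Br)cc2c1c(C=O)cn2COCC[Si](C)(C)C
A6 | alternative 2 | p-toluenesulfonylmethyl isocyanide (TosMIC) | Cc1ccc(S(=O)(=O)C[N+]#[C-])cc1
A7 | alternative 3 | 5-[6-bromo-4-methoxy-1-(2-trimethylsilylethoxymethyl)indol-3-yl]-2-(1H-pyrrol-2-yl)oxazole | COc1cc(Br)cc2c1c(-c1cnc(-c3ccc[nH]3)o1)cn2COCC[Si](C)(C)C
A8 | alternative 3 | 1-{5-[6-bromo-4-methoxy-1-(2-trimethylsilylethoxymethyl)indol-3-yl]oxazol-2-yl}ethanone oxime | COc1cc(Br)cc2c1c(-c1cnc(C(C)=NO)o1)cn2COCC[Si](C)(C)C
A9 | alternative 3 | acetylene | C#C
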